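North-west got about twice the catalyst of north-east, and its log ratio x = ln(c right-handed substrate / c left-handed substrate) at the last reading came out about twice as large too.

| setting | north-east | north-west | beta | gamma |
|---|---|---|---|---|
| left-handed substrate | 18 mM | 18 mM | 18 mM | 18 mM |
| right-handed substrate | 18 mM | 18 mM | 18 mM | 18 mM |
| reagent | 54 mM | 54 mM | 54.0 mM | 54.0 mM |
| free catalyst | 0.10 mM | 0.21 mM | 0.18 mM | 0.25 mM |
| added ligand | 0.11 mM | 0.11 mM | 0.11 mM | 0.11 mM |
| remark | run made earlier | run made earlier |  |  |
| time |  |  | 8.0 h | 8.0 h |

| run | time / h | right-handed substrate / % | left-handed substrate / % | left-handed product / % |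
|---|---|---|---|---|
| north-east | 1.00 | 51 | 30 | 8 |
| north-east | 2.50 | 50 | 20 | 16 |
| north-east | 3.00 | 47 | 22 | 14 |
| north-east | 5.00 | 50 | 17 | 19 |
| north-east | 6.00 | 48 | 14 | 18 |
| north-west | 0.417 | 48 | 28 | 14 |
| north-west | 0.833 | 49 | 18 | 16 |
| north-west | 1.50 | 49 | 15 | 18 |
| north-west | 3.00 | 48 | 7 | 22 |
| north-west | 6.00 | 48 | 3 | 24 |

(each reading ± 1.5 percentage points)

- which of the two ends with the higher excess of right-handed substrate over left-handed substrate among what is left of the two ("neither" if they lie within 2 percentage points) (beta / gamma / neither)
- excess of right-handed substrate over left-handed substrate among what is left of the two at the end, beta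
- excess of right-handed substrate over left-handed substrate among what is left of the two at the end, gamma

- free catalyst is single-handed; left-handed substrate and right-handed substrate are mirror images of each other, charged as a racemate, each of them at the stated concentration
- an excess is below zero if the other one leads

In north-west, the log slope of the left-handed substrate reads 1.06 h⁻¹ early, steeper than the 0.282 h⁻¹ late. I read this as a pseudo-first-order decay with a fading constant. So I freeze reagent and right-handed substrate, and count catalyst as a dose.

The dose number is x per mM of catalyst charged. The excess follows from x. Push the north-west reading up by two standard deviations and you get the low end of my estimate, 9.90 mM⁻¹. Push the north-east reading down the same way and you get the high end, 14.7 mM⁻¹.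

For beta, my bracket is 71.2 % to 86.8 %. For gamma, it is 84.5 % to 95.1 %. Gamma stays ahead at both ends, by more than the margin.

The forecast says gamma, with 87 % for beta and 92 % for gamma, on the ground that “The decay is not first order”. Its beta value sits at the top of my bracket, and its gamma value lies inside.

The flask gives gamma, with 72.0 % for beta, inside the bracket, and 83.7 % for gamma, just below it.

    reagent + free catalyst + left-handed substrate → free catalyst + left-handed product (k = 71.0 L² mol⁻² s⁻¹)
    reagent + free catalyst + right-handed substrate → free catalyst + right-handed product (k = 2.00 L² mol⁻² s⁻¹)
    free catalyst → spent catalyst (k = 2.90 × 10⁻⁴ s⁻¹)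
    left-handed product ⇌ right-handed product (k = 0.00180 s⁻¹)
    free catalyst + added ligand ⇌ idle complex (K = 13000 L mol⁻¹, k = 380 L mol⁻¹ s⁻¹)

Free catalyst has a half-life of 0.66 h by its own decay, far shorter than the asked time. In beta, spent catalyst stands at 97.9 % at 8.00 h, and x per mM of catalyst is 10.1 mM⁻¹, beside the carried 9.90 mM⁻¹.

Now read beta at 3.00 h, with spent catalyst at 80.5 %. Counting that share of the dose, 9.90 mM⁻¹ gives 61.5 %. The computed excess is 64.3 %.

The earlier runs and the new flask come from a simulation with constants of no real substance, and the scatter is random.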